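Ring A (C4a, C5, C6, C7, C8, C8a) bears oxygen on C6 and C8, the carboxyl carbon C1 on C8a and the alkyl arm on C4a. Along C1–C8a–C8–C7–C6–C5–C4a every second carbon is at the carbonyl level, and the two phenols are unequal (C8–OH free, C6–OMe).
Lactone ring B is disconnected at O2–C1. The C3 hydroxyl takes C1 from an aryl acetonide (benzodioxinone) that pairs C8–O with C1, so only C6–OH is open to methylation.
Ring A is disconnected at C4a–C8a, restoring the C4a and C6 ketones, to an open-chain diketo-dioxinone that closes forward by aldol condensation and aromatisation.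
The chain is cut at C5–C4a into the dianion of 6-acetonyl-dioxinone and an (R)-3-silyloxy Weinreb amide. C3 is set by Ru–BINAP hydrogenation of the β-keto ester made from 12-hydroxydodecanoic acid and Meldrum's acid.
Ring order: the dioxinone ring is purchased, ring A forms in step 8, and ring B forms in step 11 at the expense of the dioxinone ring.
Key step: step 8

Remark on the chemistry: locants C1–C8a are those of the isochroman-1-one target and are used for the same atoms in every precursor. TBS = tert-butyldimethylsilyl. The acid stage of the aromatisation is limited to acetic acid, because a mineral acid in methanol would strip the silyl ethers.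

Step 1
Reactants: 1 12-hydroxydodecanoic acid
Product: 3 12-(tert-butyldimethylsilyloxy)dodecanoic acid, via silyl ester 2 (not isolated)
Conditions: TBSCl (2.3 equiv), imidazole (5 equiv), DMF, rt; then K2CO3, MeOH/THF/H2O, rt; aq. KHSO4 to pH 4–5
Reagents that add atoms: tert-butyldimethylsilyl chloride, CC(C)(C)[Si](C)(C)Cl
Why: Imidazole-promoted silylation caps both the hydroxyl and the carboxyl group, and the subsequent carbonate hydrolysis is selective because a silyl ester is cleaved by mild aqueous base far faster than a primary alkyl silyl ether.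

Step 2
Reactants: 3 12-(tert-butyldimethylsilyloxy)dodecanoic acid; 4 Meldrum's acid (2,2-dimethyl-1,3-dioxane-4,6-dione)
Product: 6 methyl 14-(tert-butyldimethylsilyloxy)-3-oxotetradecanoate, via acyl Meldrum's acid 5 (not isolated)
Conditions: DCC (1.1 equiv), DMAP (1.5 equiv), CH2Cl2, 0 °C → rt; filter, cold aq. KHSO4 wash; then MeOH (10 equiv), toluene, 85 °C
Reagents that add atoms: methanol, CO
Why: This is the Meldrum's acid two-carbon homologation (carbodiimide C-acylation, then thermal alcoholysis with decarboxylation), and running the second stage with a limited amount of methanol in toluene keeps the medium close to neutral for the silyl ether.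

Step 3
Reactants: 6 methyl 14-(tert-butyldimethylsilyloxy)-3-oxotetradecanoate
Product: 7 methyl (R)-14-(tert-butyldimethylsilyloxy)-3-hydroxytetradecanoate
Conditions: H2 (90 bar), Ru2Cl4[(R)-BINAP]2(NEt3) (0.2 mol%), MeOH, 30 °C
Reagents that add atoms: none
Why: In the Noyori asymmetric hydrogenation the β-keto ester chelates the divalent ruthenium hydride through both carbonyl oxygens and the (R)-BINAP ligand leaves only the Si face of the C3 ketone open, which for unbranched 3-oxoalkanoates gives the (R)-carbinol, while high pressure at low temperature and the amine-containing precatalyst hold back methanolysis of the silyl ether.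

Step 4
Reactants: 7 methyl (R)-14-(tert-butyldimethylsilyloxy)-3-hydroxytetradecanoate
Product: 8 methyl (R)-3,14-bis(tert-butyldimethylsilyloxy)tetradecanoate
Conditions: TBSCl (2 equiv), imidazole (4 equiv), DMF, rt
Reagents that add atoms: tert-butyldimethylsilyl chloride, CC(C)(C)[Si](C)(C)Cl
Why: Standard imidazole-promoted silylation forms only an O–Si bond, so C3 keeps its (R) configuration, and the excess of reagent would also re-cap any primary hydroxyl laid bare in step 3.

Step 5
Reactants: 8 methyl (R)-3,14-bis(tert-butyldimethylsilyloxy)tetradecanoate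
Product: 9 (R)-3,14-bis(tert-butyldimethylsilyloxy)-N-methoxy-N-methyltetradecanamide
Conditions: MeNH(OMe)·HCl (1.6 equiv), iPrMgCl (3.1 equiv), THF, −20 → 0 °C; aq. NH4Cl
Reagents that add atoms: N,O-dimethylhydroxylamine hydrochloride, CNOC.Cl
Why: Weinreb amide formation by ester aminolysis with the chloromagnesium amide generated in situ is fast below 0 °C, where enolisation at C4 and β-elimination of the C3 silyloxy group should not compete.

Step 6
Reactants: 10 2,2,6-trimethyl-4H-1,3-dioxin-4-one; 11 acetyl chloride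
Product: 13 2,2-dimethyl-6-(2-oxopropyl)-4H-1,3-dioxin-4-one, via lithium dienolate 12 (not isolated)
Conditions: 10 (2 equiv), LiHMDS (2 equiv), THF, −78 °C; AcCl (1 equiv), −78 → −20 °C; 1 M HCl
Reagents that add atoms: none
Why: γ-Selective C-acylation of the dioxinone dienolate (a vinylogous Claisen condensation) is established for this pair of reactants, the second equivalent of dienolate serving to absorb the acidic proton of the product.

Step 7
Reactants: 13 2,2-dimethyl-6-(2-oxopropyl)-4H-1,3-dioxin-4-one; 9 (R)-3,14-bis(tert-butyldimethylsilyloxy)-N-methoxy-N-methyltetradecanamide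
Product: 15 6-[(R)-6,17-bis(tert-butyldimethylsilyloxy)-2,4-dioxoheptadecyl]-2,2-dimethyl-4H-1,3-dioxin-4-one, via dilithium dianion 14 (not isolated)
Conditions: 13 (2 equiv), LDA (4.1 equiv), THF, −78 → −40 °C; 9 (1 equiv), −78 → −20 °C; AcOH/THF quench, −40 °C
Reagents that add atoms: none
Why: In this dianion variant of the crossed Claisen condensation the carbanion generated last, the terminal one that becomes C5, is the most nucleophilic site, and a Weinreb amide transfers its acyl group only once, so the C5–C4a bond should form without touching C3.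

Step 8
Reactants: 15 6-[(R)-6,17-bis(tert-butyldimethylsilyloxy)-2,4-dioxoheptadecyl]-2,2-dimethyl-4H-1,3-dioxin-4-one
Product: 17 5-[(R)-2,13-bis(tert-butyldimethylsilyloxy)tridecyl]-7-hydroxy-2,2-dimethyl-4H-benzo[d][1,3]dioxin-4-one, via aldol carbinol 16 (not isolated)
Conditions: Et3N (5 equiv), CH2Cl2 (0.05 M), rt, 16 h; then AcOH (10 equiv), rt, 2 h
Reagents that add atoms: none
Why: Et3N reversibly removes a C7 proton (flanked by the C6 ketone and the C8 enol-ether carbon of the vinylogous ester), and the extended enolate bonds through its α-carbon C8a to the C4a ketone to give carbinol 16; dehydration across C4a–C5, completed in the AcOH stage, followed by enolisation at C6 makes ring A aromatic. The closest known reaction type is the amine-induced aldol aromatisation of diketo-dioxinones to isopropylidene-protected β-resorcylates, the laboratory counterpart of polyketide cyclase folding. The one ring closed, carbocycle A, forms in a 6-(enolexo)-exo-trig aldol mode, with the enolate C8a=C1 bond outside the new ring and the C4a carbonyl oxygen pointing away from it. No lasting stereocentre is created, since the C4a carbinol centre of 16 vanishes on dehydration, and C3 is not enolisable and stays (R). The step needs C-cyclisation at C8a to beat Claisen-type folding, O-cyclisation to a pyranone and E1cB loss of the C3 silyloxy group: C1 is locked in the dioxinone as a poor acyl acceptor, no other carbon nucleophile and ketone pair can form a six-membered ring, and an amine base ionises only the doubly activated C5 and C7 methylenes, not the singly activated C4–H that elimination would require. Acetic acid stands in for a mineral acid so that both silyl ethers survive together with the acetonide, which keeps C8–O and C1 paired and leaves C6–OH as the only free phenol.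

Step 9
Reactants: 17 5-[(R)-2,13-bis(tert-butyldimethylsilyloxy)tridecyl]-7-hydroxy-2,2-dimethyl-4H-benzo[d][1,3]dioxin-4-one
Product: 18 5-[(R)-2,13-bis(tert-butyldimethylsilyloxy)tridecyl]-7-methoxy-2,2-dimethyl-4H-benzo[d][1,3]dioxin-4-one
Conditions: MeI (2 equiv), K2CO3 (2 equiv), acetone, 40 °C
Reagents that add atoms: iodomethane, CI
Why: Williamson etherification can only strike the C6 phenol, since the C8 oxygen is held in the acetonide and both alcohols are silylated.

Step 10
Reactants: 18 5-[(R)-2,13-bis(tert-butyldimethylsilyloxy)tridecyl]-7-methoxy-2,2-dimethyl-4H-benzo[d][1,3]dioxin-4-one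
Product: 19 5-[(R)-2,13-dihydroxytridecyl]-7-methoxy-2,2-dimethyl-4H-benzo[d][1,3]dioxin-4-one
Conditions: HF·pyridine, pyridine, THF, 0 °C → rt
Reagents that add atoms: none
Why: Fluoride-driven desilylation in pyridine-buffered HF breaks only Si–O bonds, so C3 stays (R), and the aryl methyl ether and the benzodioxinone tolerate this weakly acidic medium.

Step 11
Reactants: 19 5-[(R)-2,13-dihydroxytridecyl]-7-methoxy-2,2-dimethyl-4H-benzo[d][1,3]dioxin-4-one
Product: 20 (R)-8-hydroxy-3-(11-hydroxyundecyl)-6-methoxyisochroman-1-one (CNP0140068.1)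
Conditions: NaH (1.2 equiv), THF (0.02 M), 0 °C → rt; 1 M HCl
Reagents that add atoms: none
Why: Alkoxide-induced transacylation of a salicylate acetonide: the C3 alkoxide attacks C1 in a 6-exo-trig lactonisation, the hemiketal leaving group collapses to acetone and the C8 phenoxide, ring closure is far faster than any intermolecular attack by the remote primary alkoxide at this dilution, and the C3–O bond is never broken.

Compound list
1 | 12-hydroxydodecanoic acid | OCCCCCCCCCCCC(=O)O | starting material
2 | tert-butyldimethylsilyl 12-(tert-butyldimethylsilyloxy)dodecanoate (silyl ester, not isolated) | CC(C)(C)[Si](C)(C)OCCCCCCCCCCCC(=O)O[Si](C)(C)C(C)(C)C | intermediate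
3 | 12-(tert-butyldimethylsilyloxy)dodecanoic acid | CC(C)(C)[Si](C)(C)OCCCCCCCCCCCC(=O)O | intermediate
4 | Meldrum's acid (2,2-dimethyl-1,3-dioxane-4,6-dione) | CC1(C)OC(=O)CC(=O)O1 | starting material
5 | 5-[12-(tert-butyldimethylsilyloxy)-1-hydroxydodecylidene]-2,2-dimethyl-1,3-dioxane-4,6-dione (acyl Meldrum's acid, not isolated) | CC1(C)OC(=O)C(=C(O)CCCCCCCCCCCO[Si](C)(C)C(C)(C)C)C(=O)O1 | intermediate
6 | methyl 14-(tert-butyldimethylsilyloxy)-3-oxotetradecanoate | COC(=O)CC(=O)CCCCCCCCCCCO[Si](C)(C)C(C)(C)C | intermediate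
7 | methyl (R)-14-(tert-butyldimethylsilyloxy)-3-hydroxytetradecanoate | COC(=O)C[C@@H](CCCCCCCCCCCO[Si](C)(C)C(C)(C)C)O | intermediate
8 | methyl (R)-3,14-bis(tert-butyldimethylsilyloxy)tetradecanoate | COC(=O)C[C@@H](CCCCCCCCCCCO[Si](C)(C)C(C)(C)C)O[Si](C)(C)C(C)(C)C | intermediate
9 | (R)-3,14-bis(tert-butyldimethylsilyloxy)-N-methoxy-N-methyltetradecanamide | CON(C)C(=O)C[C@@H](CCCCCCCCCCCO[Si](C)(C)C(C)(C)C)O[Si](C)(C)C(C)(C)C | intermediate
10 | 2,2,6-trimethyl-4H-1,3-dioxin-4-one | CC1=CC(=O)OC(C)(C)O1 | starting material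
11 | acetyl chloride | CC(=O)Cl | starting material
12 | lithium 2,2-dimethyl-6-methylidene-6H-1,3-dioxin-4-olate (dienolate of 10, not isolated) | C=C1C=C([O-])OC(C)(C)O1.[Li+] | intermediate
13 | 2,2-dimethyl-6-(2-oxopropyl)-4H-1,3-dioxin-4-one | CC(=O)CC1=CC(=O)OC(C)(C)O1 | intermediate
14 | dilithium dianion of 13, drawn as the bis-enolate with a terminal CH2= (not isolated) | C=C([O-])C=C1C=C([O-])OC(C)(C)O1.[Li+].[Li+] | intermediate
15 | 6-[(R)-6,17-bis(tert-butyldimethylsilyloxy)-2,4-dioxoheptadecyl]-2,2-dimethyl-4H-1,3-dioxin-4-one | CC1(C)OC(=O)C=C(CC(=O)CC(=O)C[C@@H](CCCCCCCCCCCO[Si](C)(C)C(C)(C)C)O[Si](C)(C)C(C)(C)C)O1 | intermediate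
16 | 5-[(R)-2,13-bis(tert-butyldimethylsilyloxy)tridecyl]-5-hydroxy-2,2-dimethyl-5,6-dihydro-4H-benzo[d][1,3]dioxine-4,7(8H)-dione (aldol carbinol, both C4a epimers, not isolated) | CC1(C)OC(=O)C2=C(CC(=O)CC2(O)C[C@@H](CCCCCCCCCCCO[Si](C)(C)C(C)(C)C)O[Si](C)(C)C(C)(C)C)O1 | intermediate
17 | 5-[(R)-2,13-bis(tert-butyldimethylsilyloxy)tridecyl]-7-hydroxy-2,2-dimethyl-4H-benzo[d][1,3]dioxin-4-one | CC1(C)OC(=O)c2c(C[C@@H](CCCCCCCCCCCO[Si](C)(C)C(C)(C)C)O[Si](C)(C)C(C)(C)C)cc(O)cc2O1 | intermediate
18 | 5-[(R)-2,13-bis(tert-butyldimethylsilyloxy)tridecyl]-7-methoxy-2,2-dimethyl-4H-benzo[d][1,3]dioxin-4-one | CC1(C)OC(=O)c2c(C[C@@H](CCCCCCCCCCCO[Si](C)(C)C(C)(C)C)O[Si](C)(C)C(C)(C)C)cc(OC)cc2O1 | intermediate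
19 | 5-[(R)-2,13-dihydroxytridecyl]-7-methoxy-2,2-dimethyl-4H-benzo[d][1,3]dioxin-4-one | CC1(C)OC(=O)c2c(C[C@@H](CCCCCCCCCCCO)O)cc(OC)cc2O1 | intermediate
20 | (R)-8-hydroxy-3-(11-hydroxyundecyl)-6-methoxyisochroman-1-one | COc1cc(O)c2c(c1)C[C@@H](CCCCCCCCCCCO)OC2=O | target

Total step count: 11.
Longest linear sequence: 10 steps (steps 1–5 and 7–11, from 1). Step 6 is the side branch.

Steps most likely to fail

1. Step 7.
- Risk: The strongly basic dianion may take a C4 proton from the amide instead of adding to it, which opens β-elimination of the silyloxy group. Acyl transfer may also be too slow at the temperatures the dianion tolerates.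
- Fallback: It sets out from 9 (with 13) and comes back at 15, replacing acyl substitution by aldol addition and oxidation. DIBAL-H (THF, −78 °C) reduces the Weinreb amide to (R)-3,14-bis(tert-butyldimethylsilyloxy)tetradecanal F1. Dianion 14 adds to this much more electrophilic carbonyl at −78 °C. This gives 6-[(6R)-6,17-bis(tert-butyldimethylsilyloxy)-4-hydroxy-2-oxoheptadecyl]-2,2-dimethyl-4H-1,3-dioxin-4-one F2 as an inconsequential mixture of carbinol epimers. Dess–Martin periodinane (1.1 equiv, CH2Cl2, rt) then oxidises the C4a carbinol to the diketone 15.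

2. Step 8.
- Risk: The aldol closure may be outrun by O-cyclisation with loss of the acetonide. It may also be undercut by elimination of the C3 silyloxy group, or stall before dehydration.
- Fallback: It sets out from 9 and comes back at 20, building ring A by cycloaddition instead of aldol folding.
  - The aldehyde F1 (DIBAL-H on 9, as above) undergoes Corey–Fuchs olefination (CBr4, PPh3, CH2Cl2, 0 °C) to (R)-1,1-dibromo-4,15-bis(tert-butyldimethylsilyloxy)pentadec-1-ene F3.
  - nBuLi (2.1 equiv, THF, −78 °C) followed by ClCO2Me gives methyl (R)-5,16-bis(tert-butyldimethylsilyloxy)hexadec-2-ynoate F4.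
  - Heating F4 with Brassard's diene, (E)-1,3-dimethoxy-1-(trimethylsilyloxy)buta-1,3-diene, in toluene at 120 °C (sealed tube) effects a Diels–Alder reaction. The nucleophilic CH2 terminus of the diene bonds to the β-carbon (C4a) and the ketene-acetal carbon to C8a. The product is methyl 2-[(R)-2,13-bis(tert-butyldimethylsilyloxy)tridecyl]-4,6-dimethoxy-6-(trimethylsilyloxy)cyclohexa-1,4-diene-1-carboxylate F5.
  - On silica gel F5 loses methanol and the trimethylsilyl group. This gives methyl 6-[(R)-2,13-bis(tert-butyldimethylsilyloxy)tridecyl]-2-hydroxy-4-methoxybenzoate F6, in which the diene has already differentiated C6–OMe from C8–OH.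
  - HF·pyridine gives methyl 6-[(R)-2,13-dihydroxytridecyl]-2-hydroxy-4-methoxybenzoate F7, and catalytic p-TsOH in toluene at 60 °C closes the six-membered lactone to 20.

3. Step 3.
- Risk: HCl released from the precatalyst may methanolyse the primary silyl ether. Turnover may also be low under the mild conditions chosen to prevent that.
- Fallback: It sets out from 3 and comes back at 9, setting C3 by asymmetric C–C bond formation instead of ketone reduction.
  - BH3·SMe2 (THF, 0 °C) gives 12-(tert-butyldimethylsilyloxy)dodecan-1-ol F8, and Swern oxidation gives 12-(tert-butyldimethylsilyloxy)dodecanal F9.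
  - Brown allylation with B-allyldiisopinocampheylborane prepared from (+)-α-pinene (Et2O, −78 °C; NaOH, H2O2) should give the (R)-carbinol expected for unbranched aldehydes, (R)-15-(tert-butyldimethylsilyloxy)pentadec-1-en-4-ol F10.
  - TBSCl and imidazole give (R)-4,15-bis(tert-butyldimethylsilyloxy)pentadec-1-ene F11.
  - Ozonolysis (O3, CH2Cl2, −78 °C; PPh3) gives the aldehyde F1, and Pinnick oxidation (NaClO2, NaH2PO4, 2-methyl-2-butene, tBuOH/H2O) gives (R)-3,14-bis(tert-butyldimethylsilyloxy)tetradecanoic acid F12.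
  - Coupling of F12 with MeNH(OMe)·HCl (EDC·HCl, iPr2NEt, CH2Cl2) gives 9.

Further compounds
F1 | step 7 | (R)-3,14-bis(tert-butyldimethylsilyloxy)tetradecanal | O=CC[C@@H](CCCCCCCCCCCO[Si](C)(C)C(C)(C)C)O[Si](C)(C)C(C)(C)C
F2 | step 7 | 6-[(6R)-6,17-bis(tert-butyldimethylsilyloxy)-4-hydroxy-2-oxoheptadecyl]-2,2-dimethyl-4H-1,3-dioxin-4-one (carbinol epimers) | CC1(C)OC(=O)C=C(CC(=O)CC(O)C[C@@H](CCCCCCCCCCCO[Si](C)(C)C(C)(C)C)O[Si](C)(C)C(C)(C)C)O1
F3 | step 8 | (R)-1,1-dibromo-4,15-bis(tert-butyldimethylsilyloxy)pentadec-1-ene | BrC(Br)=CC[C@@H](CCCCCCCCCCCO[Si](C)(C)C(C)(C)C)O[Si](C)(C)C(C)(C)C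
F4 | step 8 | methyl (R)-5,16-bis(tert-butyldimethylsilyloxy)hexadec-2-ynoate | COC(=O)C#CC[C@@H](CCCCCCCCCCCO[Si](C)(C)C(C)(C)C)O[Si](C)(C)C(C)(C)C
F5 | step 8 | methyl 2-[(R)-2,13-bis(tert-butyldimethylsilyloxy)tridecyl]-4,6-dimethoxy-6-(trimethylsilyloxy)cyclohexa-1,4-diene-1-carboxylate (acetal epimers) | COC(=O)C1=C(C[C@@H](CCCCCCCCCCCO[Si](C)(C)C(C)(C)C)O[Si](C)(C)C(C)(C)C)CC(OC)=CC1(OC)O[Si](C)(C)C
F6 | step 8 | methyl 6-[(R)-2,13-bis(tert-butyldimethylsilyloxy)tridecyl]-2-hydroxy-4-methoxybenzoate | COC(=O)c1c(O)cc(OC)cc1C[C@@H](CCCCCCCCCCCO[Si](C)(C)C(C)(C)C)O[Si](C)(C)C(C)(C)C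
F7 | step 8 | methyl 6-[(R)-2,13-dihydroxytridecyl]-2-hydroxy-4-methoxybenzoate | COC(=O)c1c(O)cc(OC)cc1C[C@@H](CCCCCCCCCCCO)O
F8 | step 3 | 12-(tert-butyldimethylsilyloxy)dodecan-1-ol | CC(C)(C)[Si](C)(C)OCCCCCCCCCCCCO
F9 | step 3 | 12-(tert-butyldimethylsilyloxy)dodecanal | CC(C)(C)[Si](C)(C)OCCCCCCCCCCCC=O
F10 | step 3 | (R)-15-(tert-butyldimethylsilyloxy)pentadec-1-en-4-ol | C=CC[C@@H](CCCCCCCCCCCO[Si](C)(C)C(C)(C)C)O
F11 | step 3 | (R)-4,15-bis(tert-butyldimethylsilyloxy)pentadec-1-ene | C=CC[C@@H](CCCCCCCCCCCO[Si](C)(C)C(C)(C)C)O[Si](C)(C)C(C)(C)C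
F12 | step 3 | (R)-3,14-bis(tert-butyldimethylsilyloxy)tetradecanoic acid | OC(=O)C[C@@H](CCCCCCCCCCCO[Si](C)(C)C(C)(C)C)O[Si](C)(C)C(C)(C)C
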